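## Structural features

18 is an achiral isoflavone: benzo ring A is fused through C4a–C8a to pyranone ring C, which carries the 2,4,5-trimethoxyphenyl ring B at C3 through the C3–C1' bond. There is no stereocentre and no stereogenic double bond, so every problem is one of regiochemistry. Ring A is hexasubstituted: C4a (the C4 carbonyl), C5 (OH, hydrogen-bonded to C4=O), C6 (prenyl), C7 (OH), C8 (OMe) and C8a (O1). Its four oxygens have three different fates (two free, one methylated, one in ring C), and the prenyl carbon sits between the two free hydroxyls. Fragile points are the prenyl olefin (it cyclises onto an ortho hydroxyl under protic or Lewis acid), the para pair O5/O8 (a masked hydroquinone towards oxidants), the pyranone (opened by hot alkali) and the electron-rich ring B (a competitor in electrophilic steps). The real difficulty is ring A: a 2,4,6-trihydroxy-3-methoxyphenyl ketone can close ring C on either ortho hydroxyl (8-methoxy versus 6-methoxy chromone), and O- versus C-prenylation of a phloroglucinol-type ring has no structural bias. The key step exploits two features. The run C8a(O)–C8(OMe)–C7(O)–C6(C) has the substitution of a squarate-derived cyclobutenone, and the remaining pair C4a(H)–C5(O) is an alkoxyacetylene. The meta relation of the oxygens on C8a and C5 is what a ketene–ynol ether benzannulation delivers, and it leaves the hydroxyl on C8a as the only free one next to the only unsubstituted carbon, C4a.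

## Logic of the disconnections

18 ⇒ 17. Bond cut: the C=C bond of the side chain on C6 (the =CMe2 terminus is exchanged for =CH2). The prenyl group is the most acid-sensitive part of 18, and as an allyl group it survives every acidic step. The gain is that all Lewis-acid chemistry precedes the olefin exchange. The demand is a cross-metathesis that tolerates two free phenols and leaves the enone of ring C alone.

17 ⇒ 16. Bonds cut: O5–ethyl and O7–isopropyl. Neither alkyl group is put on in a separate protection step: the isopropyl group comes with 1 and the ethyl group with 7. The gain is a single deprotection. The demand is cleavage of a secondary ether and of a peri-chelated primary ether in the presence of four methyl ethers.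

16 ⇒ 14 (through 15). Bonds cut: O1–C2 and C2=C3, with C2 as a one-carbon unit at the formate oxidation level. In 14 only one hydroxyl ortho to the ketone is free, so ring C can close in one direction only. The demand is that O5 stays alkylated until ring C exists.

14 ⇒ 12 + 13. Bond cut: C4–C4a. 12 has one unsubstituted ring carbon, and it lies ortho to its one free hydroxyl. Ring B enters complete from a commercial acid. The demand is C-acylation under conditions that spare the allyl group and the secondary ether.

12 ⇒ 6 + 7 (through 8, 9, 10 and 11). Bonds cut: C8a–C4a and C5–C6; the C8a–C8 bond of the four-membered ring is broken and re-formed on the way. Ring A is assembled from a four-carbon piece and a two-carbon piece that already carry every substituent in the right order. The gain is that a hexasubstitution problem shrinks to the orientation of one cycloaddition, and no symmetric polyphenol has to be differentiated. The demand is bimolecular capture of a vinylketene by the ynol ether in the correct sense, followed by productive electrocyclisation.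

6 ⇒ 4. Bonds cut: C8–H and O8–CH3. The C8 methyl ether is installed on an sp3 carbinol, where it cannot be confused with any other oxygen of the later arene. The demand is hydride delivery to the carbonyl next to the alkoxy-bearing carbon and a non-acidic methylation.

4 ⇒ 1 + 2. Bond cut: the bond between the ring carbon that becomes C6 and the allyl CH2. 1 is a commercial, symmetric four-carbon unit, and addition followed by acid makes it unsymmetrical in one operation. The demand is mono-addition.

## Other disconnections considered

Alternative 1: This is the route drawn first. Cut C4–C4a, then O1–C2 and C2–C3, on a preformed polyphenol. Houben–Hoesch or Friedel–Crafts acylation of 2-methoxyphloroglucinol A1 with the arylacetic acid unit gives deoxybenzoin A2, a one-carbon reagent closes ring C, and a prenyl halide is then brought to C6. The chosen plan is preferred on structural grounds. In A2 the ketone has two free ortho hydroxyls that differ only in a remote neighbour, so closure can give the 8-methoxy chromone A3 as well as its 6-methoxy isomer A4; the two are in principle interconvertible by ring opening under acid (Wessely–Moser rearrangement). The prenyl electrophile then meets O7, O5 and C6 of A3 with no bias for carbon. Curing both needs selective protection of a symmetric triol, which costs the steps the short count seems to save. In the chosen route the ambiguity does not arise, because O1, O5, O7 and O8 come from four different atoms of 6 and 7.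

Alternative 2: Cut C3–C1'. The forward key step is a Suzuki–Miyaura coupling of 3-iodochromone A5 with arylboronic acid A6. The C3–C1' bond is the easiest bond of the molecule. A5 still needs a 2-hydroxyacetophenone with the complete, differentiated ring A, which is the same regiochemical problem as in alternative 1. The C6 side chain must either be added afterwards to a phloroglucinol-type ring or be carried through an iodine-mediated ring closure, where an olefin next to an oxygen is open to iodoetherification. The disconnection removes none of the real difficulty and is longer (enaminone, iodocyclisation, coupling) than acylation with 13 plus one-carbon insertion.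

Alternative 3: Cut C4–C4a as the ring-closing bond of ring C (closure at carbon instead of at oxygen). A phenol is O-vinylated to the (Z)-3-aryloxy-2-arylacrylic acid A7, which closes by intramolecular Friedel–Crafts acylation. This is unconventional for ring C, but A7 needs the same pentasubstituted phenol 12, so ring A is not simplified at all. Only the isomer of A7 with the carboxyl group cis to the aryloxy group can close, and closure onto the hindered C4a calls for strong acid media that endanger the allyl group and the secondary ether. The sequence is also one step longer than steps 4 and 5. The benzannulation is kept because it is the disconnection that acts on ring A.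

Key step: step 3

Remark: 1, 2, 7 and 13 are taken as commercial; 18 has no stereocentre, and the stereocentres of 3, 5, 6, 9 and 11 are formed racemic and are lost on aromatisation.

## Steps

Step 1
Reactants: 1 diisopropyl squarate (3,4-diisopropoxycyclobut-3-ene-1,2-dione); 2 allylmagnesium bromide
Product: 4 3-allyl-4-isopropoxycyclobut-3-ene-1,2-dione, via carbinol 3 (not isolated)
Conditions: 2 (1.05 equiv), THF, −78 °C; 1 M HCl quench; crude 3, 12 M HCl (cat.), CH2Cl2, 23 °C
Reagents that add atoms: none
Why: 1,2-Addition of the Grignard reagent to one carbonyl of 1 gives 3; acid ionises the tertiary carbinol to an alkoxy-stabilised cyclobutenyl cation that takes up water at the distal alkoxy carbon and loses propan-2-ol, the standard squarate to 3-alkylcyclobutenedione sequence. Allyl is used instead of prenyl because an allyl Grignard reagent gives one constitution whichever terminus attacks.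

Step 2
Reactants: 4 3-allyl-4-isopropoxycyclobut-3-ene-1,2-dione
Product: 6 2-allyl-3-isopropoxy-4-methoxycyclobut-2-en-1-one (racemic), via hydroxycyclobutenone 5 (not isolated)
Conditions: LiAlH(O-t-Bu)3 (1.1 equiv), THF, −78 → −20 °C; aq. potassium sodium tartrate; crude 5, MeI, Ag2O, CH2Cl2, 23 °C, dark
Reagents that add atoms: iodomethane, CI
Why: The bulky hydride reduces the more electrophilic carbonyl, the one bonded to the isopropoxy-bearing carbon (the other is a vinylogous ester), and neutral Purdie methylation caps the acid-labile secondary alcohol without ionising it. The new stereocentre is racemic and is destroyed in step 3.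

Step 3
Reactants: 6 2-allyl-3-isopropoxy-4-methoxycyclobut-2-en-1-one; 7 ethoxyacetylene
Product: 12 4-allyl-5-ethoxy-3-isopropoxy-2-methoxyphenol, via vinylketene 8 (not isolated), via vinylcyclobutenone 9 (not isolated), via dienylketene 10 (not isolated), via cyclohexadienone 11 (not isolated)
Conditions: 7 (3 equiv), toluene, 80 °C, sealed tube, argon; excess 7 evaporated; then xylene, 135 °C
Reagents that add atoms: none
Why: Heating opens 6 by a conrotatory 4π-electrocyclic reaction, the C4 methoxy donor turning outward, to vinylketene 8; the nucleophilic CH terminus of ynol ether 7 attacks the ketene carbon and a regiospecific [2+2] cycloaddition gives 9, in which the new bonds are C8a–C4a and C5–C6. A second 4π opening of 9 gives dienylketene 10, and ring A is closed by a thermal disrotatory 6π-electrocyclisation that joins C8a to C8; tautomerisation of cyclohexadienone 11 (loss of the C8 hydrogen, the methoxy group stays) gives phenol 12. The closest known reaction type is the Danheiser benzannulation of cyclobutenones with alkoxyacetylenes. Net, the two alkyne carbons are inserted between the carbonyl carbon and the allyl-bearing carbon of the four-membered ring, so the order O(C8a), OMe(C8), O-i-Pr(C7), allyl(C6), OEt(C5), H(C4a) follows from the connectivity of 6 and the polarity of 7 alone. The selectivity needed is the orientation of the [2+2] step, which is secured by the polarisation of the ynol ether (the general sense of ketene–ynol ether cycloadditions) and places the ethoxy group meta to the new hydroxyl. Only the rotamer of 10 with the alkenyl arm turned inward can close, and because both ring openings are reversible the other rotamers are returned and drained through the irreversible aromatisation. The stereocentres of 6, 9 and 11 all vanish, and the methoxy donor at C4 of 6 should lower the barrier of the first opening so that 8 forms below the temperature at which 7 fragments.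

Step 4
Reactants: 12 4-allyl-5-ethoxy-3-isopropoxy-2-methoxyphenol; 13 2,4,5-trimethoxyphenylacetic acid
Product: 14 1-(3-allyl-2-ethoxy-6-hydroxy-4-isopropoxy-5-methoxyphenyl)-2-(2,4,5-trimethoxyphenyl)ethan-1-one
Conditions: 13 (1.5 equiv), (CF3CO)2O (3 equiv), 85% H3PO4 (cat.), CH2Cl2, 0 → 23 °C; aq. NaHCO3
Reagents that add atoms: none
Why: Friedel–Crafts acylation by the mixed trifluoroacetic anhydride of 13 at C4a, the only unsubstituted position of 12, which is activated by an ortho hydroxyl, an ortho ethoxy and a para isopropoxy group. Transient O-trifluoroacetylation of the phenol is undone by the bicarbonate work-up, and the mild protic medium should spare the allyl group and the secondary ether.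

Step 5
Reactants: 14 1-(3-allyl-2-ethoxy-6-hydroxy-4-isopropoxy-5-methoxyphenyl)-2-(2,4,5-trimethoxyphenyl)ethan-1-one
Product: 16 6-allyl-5-ethoxy-7-isopropoxy-8-methoxy-3-(2,4,5-trimethoxyphenyl)-4H-chromen-4-one, via enaminone 15 (not isolated)
Conditions: Me2NCH(OMe)2 (3 equiv), toluene, 90 °C
Reagents that add atoms: N,N-dimethylformamide dimethyl acetal, COC(OC)N(C)C
Why: Condensation at the doubly activated methylene gives enaminone 15, and the single free ortho hydroxyl (on C8a) adds to its β-carbon and expels dimethylamine, which closes ring C (standard deoxybenzoin to isoflavone conversion). With O5 held as the ethyl ether there is only one direction of closure.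

Step 6
Reactants: 16 6-allyl-5-ethoxy-7-isopropoxy-8-methoxy-3-(2,4,5-trimethoxyphenyl)-4H-chromen-4-one
Product: 17 6-allyl-5,7-dihydroxy-8-methoxy-3-(2,4,5-trimethoxyphenyl)-4H-chromen-4-one
Conditions: BCl3 (6 equiv), CH2Cl2, −78 → 23 °C; MeOH, then H2O
Reagents that add atoms: none
Why: BCl3 cleaves the secondary isopropyl ether at O7 by an SN1-like path and the ethyl ether at O5 through the six-membered boron chelate with the C4 carbonyl (peri-assisted dealkylation). The four unchelated methyl ethers and the C-allyl group should not be attacked at or below room temperature.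

Step 7
Reactants: 17 6-allyl-5,7-dihydroxy-8-methoxy-3-(2,4,5-trimethoxyphenyl)-4H-chromen-4-one
Product: 18 6-prenylisocaviunin (5,7-dihydroxy-8-methoxy-6-(3-methylbut-2-en-1-yl)-3-(2,4,5-trimethoxyphenyl)-4H-chromen-4-one)
Conditions: second-generation Grubbs catalyst (H2IMes)(PCy3)Cl2Ru=CHPh (5 mol %), 2-methylbut-2-ene/CH2Cl2, 40 °C, sealed
Reagents that add atoms: 2-methylbut-2-ene, CC=C(C)C
Why: Olefin cross-metathesis of the terminal allyl group with excess 2-methylbut-2-ene exchanges =CH2 for =CMe2 with loss of propene, a standard allyl-to-prenyl conversion that tolerates free phenols. The trisubstituted product should not re-enter the cycle, and the enone double bond of ring C is inert.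

## Compound list

1 | diisopropyl squarate (3,4-diisopropoxycyclobut-3-ene-1,2-dione) | CC(C)OC1=C(OC(C)C)C(=O)C1=O | starting material
2 | allylmagnesium bromide | C=CC[Mg]Br | starting material
3 | 4-allyl-4-hydroxy-2,3-diisopropoxycyclobut-2-en-1-one (racemic) | C=CCC1(O)C(OC(C)C)=C(OC(C)C)C1=O | intermediate
4 | 3-allyl-4-isopropoxycyclobut-3-ene-1,2-dione | C=CCC1=C(OC(C)C)C(=O)C1=O | intermediate
5 | 2-allyl-4-hydroxy-3-isopropoxycyclobut-2-en-1-one (racemic) | C=CCC1=C(OC(C)C)C(O)C1=O | intermediate
6 | 2-allyl-3-isopropoxy-4-methoxycyclobut-2-en-1-one (racemic) | C=CCC1=C(OC(C)C)C(OC)C1=O | intermediate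
7 | ethoxyacetylene | CCOC#C | starting material
8 | (3Z)-2-allyl-3-isopropoxy-4-methoxybuta-1,3-dien-1-one | C=CCC(=C=O)/C(OC(C)C)=C/OC | intermediate
9 | 4-allyl-3-ethoxy-4-[(Z)-1-isopropoxy-2-methoxyvinyl]cyclobut-2-en-1-one (racemic) | O=C1C=C(OCC)C1(CC=C)/C(OC(C)C)=C/OC | intermediate
10 | (3E,5Z)-4-allyl-3-ethoxy-5-isopropoxy-6-methoxyhexa-1,3,5-trien-1-one | O=C=C/C(OCC)=C(CC=C)\C(OC(C)C)=C\OC | intermediate
11 | 4-allyl-3-ethoxy-5-isopropoxy-6-methoxycyclohexa-2,4-dien-1-one (racemic) | O=C1C=C(OCC)C(CC=C)=C(OC(C)C)C1OC | intermediate
12 | 4-allyl-5-ethoxy-3-isopropoxy-2-methoxyphenol | C=CCc1c(OCC)cc(O)c(OC)c1OC(C)C | intermediate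
13 | 2,4,5-trimethoxyphenylacetic acid | COc1cc(OC)c(CC(=O)O)cc1OC | starting material
14 | 1-(3-allyl-2-ethoxy-6-hydroxy-4-isopropoxy-5-methoxyphenyl)-2-(2,4,5-trimethoxyphenyl)ethan-1-one | C=CCc1c(OCC)c(C(=O)Cc2cc(OC)c(OC)cc2OC)c(O)c(OC)c1OC(C)C | intermediate
15 | 1-(3-allyl-2-ethoxy-6-hydroxy-4-isopropoxy-5-methoxyphenyl)-3-(dimethylamino)-2-(2,4,5-trimethoxyphenyl)prop-2-en-1-one (double-bond geometry of no consequence) | C=CCc1c(OCC)c(C(=O)C(=CN(C)C)c2cc(OC)c(OC)cc2OC)c(O)c(OC)c1OC(C)C | intermediate
16 | 6-allyl-5-ethoxy-7-isopropoxy-8-methoxy-3-(2,4,5-trimethoxyphenyl)-4H-chromen-4-one | COc1cc(OC)c(-c2coc3c(OC)c(OC(C)C)c(CC=C)c(OCC)c3c2=O)cc1OC | intermediate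
17 | 6-allyl-5,7-dihydroxy-8-methoxy-3-(2,4,5-trimethoxyphenyl)-4H-chromen-4-one | COc1cc(OC)c(-c2coc3c(OC)c(O)c(CC=C)c(O)c3c2=O)cc1OC | intermediate
18 | 6-prenylisocaviunin | COc1cc(OC)c(-c2coc3c(OC)c(O)c(CC=C(C)C)c(O)c3c2=O)cc1OC | target

## Step count and least certain steps

Total step count: 7. Longest linear sequence: 7 steps (1 to 18); 2, 7 and 13 enter as commercial reagents.

Step 3 (key step). The bimolecular [2+2] capture of vinylketene 8 may lose to its reversion and slow oligomerisation, or 7 may fragment by a retro-ene path before capture is complete. In addition, the rotamer of the dienylketene with the allyl group turned inward may leave by intramolecular ketene–olefin cycloaddition instead of reverting. Fallback: the same ring A is made by an intramolecular cyclobutenone ring expansion (Moore rearrangement). It sets out from 4. 1-(tert-Butoxy)vinyllithium F1 (tert-butyl vinyl ether, t-BuLi, THF, −78 → 0 °C) is added at −78 °C to the carbonyl next to the isopropoxy-bearing carbon. The tertiary alkoxide is methylated in the same flask with methyl triflate to give 2-allyl-4-(1-tert-butoxyvinyl)-3-isopropoxy-4-methoxycyclobut-2-en-1-one F2. Heating in toluene at 110 °C brings about 4π ring opening and 6π ring closure within one molecule and gives 2-allyl-5-tert-butoxy-3-isopropoxy-4-methoxyphenol F3, whose free hydroxyl is the one on C5. Ethylation (EtI, K2CO3, DMF) gives 2-allyl-5-tert-butoxy-1-ethoxy-3-isopropoxy-4-methoxybenzene F4, and CF3CO2H with Et3SiH in CH2Cl2 removes the tert-butyl group and comes back to the route at 12. In this variant the allyl group sits on the ketene α-carbon, too close for cycloaddition; the price is two more steps.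

Step 2. Hydride may be delivered to the vinylogous-ester carbonyl, or carbinol 5 may ionise with loss of propan-2-ol during work-up or on the silver salt. Fallback: the detour given under step 3 sets out from 4 and comes back at 12 without any reduction and without a secondary 4-hydroxycyclobutenone; it makes no compound beyond F1 to F4.

Step 4. O-Acylation of the phenol may outrun C-acylation at the hindered C4a, or acid may promote hydration or migration of the allyl double bond. Fallback: carbonyl addition replaces electrophilic acylation. From 12, ortho-formylation with MgCl2, Et3N and paraformaldehyde in MeCN gives 3-allyl-2-ethoxy-6-hydroxy-4-isopropoxy-5-methoxybenzaldehyde F5. (2,4,5-Trimethoxybenzyl)magnesium chloride F6 (2.2 equiv, THF, −78 °C) adds to give 1-(3-allyl-2-ethoxy-6-hydroxy-4-isopropoxy-5-methoxyphenyl)-2-(2,4,5-trimethoxyphenyl)ethan-1-ol F7. MnO2 in CH2Cl2 oxidises the benzylic alcohol and comes back to the route at 14.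

Step 6. Cleavage of the primary ethyl ether at O5 may stay incomplete, or, when the reaction is forced, the C8 methyl group may be lost through the neighbouring O7 borate. Fallback: O5 is carried as a second isopropyl ether, so that both groups leave by the easy secondary-ether path. From 4 the detour of step 3 is followed through F2 to F3. 2-Bromopropane with K2CO3 in DMF gives 2-allyl-5-tert-butoxy-1,3-diisopropoxy-4-methoxybenzene F8, and CF3CO2H with Et3SiH gives 4-allyl-3,5-diisopropoxy-2-methoxyphenol F9. Acylation with 13 as in step 4 gives 1-(3-allyl-6-hydroxy-2,4-diisopropoxy-5-methoxyphenyl)-2-(2,4,5-trimethoxyphenyl)ethan-1-one F10. Me2NCH(OMe)2 gives, through enaminone F11, 6-allyl-5,7-diisopropoxy-8-methoxy-3-(2,4,5-trimethoxyphenyl)-4H-chromen-4-one F12. BCl3 at −78 → 0 °C comes back to the route at 17.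

Step 7. The catalyst may be deactivated by chelation to the phenols that flank the allyl group, or a ruthenium hydride may move the double bond into conjugation before metathesis. Fallback: the metathesis is run on a substrate without free phenols. From 17, Ac2O and pyridine give 6-allyl-8-methoxy-4-oxo-3-(2,4,5-trimethoxyphenyl)-4H-chromene-5,7-diyl diacetate F13. Cross-metathesis with 2-methylbut-2-ene and the same catalyst gives 8-methoxy-6-(3-methylbut-2-en-1-yl)-4-oxo-3-(2,4,5-trimethoxyphenyl)-4H-chromene-5,7-diyl diacetate F14. Methanolysis with K2CO3 in MeOH at 0 °C comes back to the route at 18.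

## Further compounds

F1 | step 3 | 1-(tert-butoxy)vinyllithium | [Li]C(=C)OC(C)(C)C
F2 | step 3 | 2-allyl-4-(1-tert-butoxyvinyl)-3-isopropoxy-4-methoxycyclobut-2-en-1-one (racemic) | C=CCC1=C(OC(C)C)C(OC)(C(=C)OC(C)(C)C)C1=O
F3 | step 3 | 2-allyl-5-tert-butoxy-3-isopropoxy-4-methoxyphenol | C=CCc1c(O)cc(OC(C)(C)C)c(OC)c1OC(C)C
F4 | step 3 | 2-allyl-5-tert-butoxy-1-ethoxy-3-isopropoxy-4-methoxybenzene | C=CCc1c(OCC)cc(OC(C)(C)C)c(OC)c1OC(C)C
F0 | step 2 | none | none
F5 | step 4 | 3-allyl-2-ethoxy-6-hydroxy-4-isopropoxy-5-methoxybenzaldehyde | C=CCc1c(OCC)c(C=O)c(O)c(OC)c1OC(C)C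
F6 | step 4 | (2,4,5-trimethoxybenzyl)magnesium chloride | COc1cc(OC)c(C[Mg]Cl)cc1OC
F7 | step 4 | 1-(3-allyl-2-ethoxy-6-hydroxy-4-isopropoxy-5-methoxyphenyl)-2-(2,4,5-trimethoxyphenyl)ethan-1-ol (racemic) | C=CCc1c(OCC)c(C(O)Cc2cc(OC)c(OC)cc2OC)c(O)c(OC)c1OC(C)C
F8 | step 6 | 2-allyl-5-tert-butoxy-1,3-diisopropoxy-4-methoxybenzene | C=CCc1c(OC(C)C)cc(OC(C)(C)C)c(OC)c1OC(C)C
F9 | step 6 | 4-allyl-3,5-diisopropoxy-2-methoxyphenol | C=CCc1c(OC(C)C)cc(O)c(OC)c1OC(C)C
F10 | step 6 | 1-(3-allyl-6-hydroxy-2,4-diisopropoxy-5-methoxyphenyl)-2-(2,4,5-trimethoxyphenyl)ethan-1-one | C=CCc1c(OC(C)C)c(C(=O)Cc2cc(OC)c(OC)cc2OC)c(O)c(OC)c1OC(C)C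
F11 | step 6 | 1-(3-allyl-6-hydroxy-2,4-diisopropoxy-5-methoxyphenyl)-3-(dimethylamino)-2-(2,4,5-trimethoxyphenyl)prop-2-en-1-one | C=CCc1c(OC(C)C)c(C(=O)C(=CN(C)C)c2cc(OC)c(OC)cc2OC)c(O)c(OC)c1OC(C)C
F12 | step 6 | 6-allyl-5,7-diisopropoxy-8-methoxy-3-(2,4,5-trimethoxyphenyl)-4H-chromen-4-one | COc1cc(OC)c(-c2coc3c(OC)c(OC(C)C)c(CC=C)c(OC(C)C)c3c2=O)cc1OC
F13 | step 7 | 6-allyl-8-methoxy-4-oxo-3-(2,4,5-trimethoxyphenyl)-4H-chromene-5,7-diyl diacetate | COc1cc(OC)c(-c2coc3c(OC)c(OC(C)=O)c(CC=C)c(OC(C)=O)c3c2=O)cc1OC
F14 | step 7 | 8-methoxy-6-(3-methylbut-2-en-1-yl)-4-oxo-3-(2,4,5-trimethoxyphenyl)-4H-chromene-5,7-diyl diacetate | COc1cc(OC)c(-c2coc3c(OC)c(OC(C)=O)c(CC=C(C)C)c(OC(C)=O)c3c2=O)cc1OC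
A1 | alternative 1 | 2-methoxybenzene-1,3,5-triol (2-methoxyphloroglucinol) | COc1c(O)cc(O)cc1O
A2 | alternative 1 | 1-(2,4,6-trihydroxy-3-methoxyphenyl)-2-(2,4,5-trimethoxyphenyl)ethan-1-one | COc1c(O)cc(O)c(C(=O)Cc2cc(OC)c(OC)cc2OC)c1O
A3 | alternative 1 | 5,7-dihydroxy-8-methoxy-3-(2,4,5-trimethoxyphenyl)-4H-chromen-4-one | COc1cc(OC)c(-c2coc3c(OC)c(O)cc(O)c3c2=O)cc1OC
A4 | alternative 1 | 5,7-dihydroxy-6-methoxy-3-(2,4,5-trimethoxyphenyl)-4H-chromen-4-one | COc1cc(OC)c(-c2coc3cc(O)c(OC)c(O)c3c2=O)cc1OC
A5 | alternative 2 | 3-iodo-8-methoxy-5,7-bis(methoxymethoxy)-4H-chromen-4-one | COCOc1cc(OCOC)c2c(=O)c(I)coc2c1OC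
A6 | alternative 2 | (2,4,5-trimethoxyphenyl)boronic acid | COc1cc(OC)c(B(O)O)cc1OC
A7 | alternative 3 | (Z)-3-(4-allyl-5-ethoxy-3-isopropoxy-2-methoxyphenoxy)-2-(2,4,5-trimethoxyphenyl)acrylic acid | C=CCc1c(OCC)cc(O/C=C(\C(=O)O)c2cc(OC)c(OC)cc2OC)c(OC)c1OC(C)C
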